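**Retrosynthetic overview**
- 17 ⇐ 16: both oxiranes are made in the last step by one twofold chiral-dioxirane epoxidation of the two trisubstituted alkenes, which sets C3, C4 and C10 together.
- 16 ⇐ 13: the ring angelate comes from Mitsunobu inversion of the Luche alcohol at C5; the C6 oxygen comes from a Rubottom oxidation (trans to the side chain) and is carried as a TBS ether.
- 13 ⇐ 3: the side chain is grown from the isopropenyl methyl by allylic chlorination, N-oxide oxidation to the enal, Brown allylation (sets C8), cross-metathesis to the prenyl end and angeloylation.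
- 3 ⇐ (S)-carvone 1, which supplies the six-membered ring and the C1 stereocentre.
- Ring order: cyclohexene (from 1, never opened), then side-chain oxirane and ring oxirane together in step 10.

Assumption: the SMILES is read literally, i.e. ring (as 7-oxabicyclo[4.1.0]heptane) 1R,2R,3R,4R,6R, side-chain acyloxy carbon S, side-chain oxirane CH R, both esters Z (angelates); labels used below: C1 ring carbon bearing the side chain, C2 ring CH2, C3/C4 ring alkene then oxirane (C4 bears CH3), C5 ring angelate carbon (the carvone carbonyl), C6 ring carbinol, C7 methylidene-bearing carbon, C8 side-chain carbinol, C9 CH2, C10 side-chain oxirane CH, C11 CMe2; β is the face of the side chain at C1.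

**Step 1**
Reactants: 1 (S)-(+)-carvone
Product: 3 (5R,6R)-6-(tert-butyldimethylsilyloxy)carvone, via silyl dienol ether 2 (not isolated)
Conditions: LiN(iPr)2, THF, −78 °C; TBSCl, DMPU, −78 °C → rt; evaporate, take up in hexane/CH2Cl2; mCPBA, NaHCO3, −15 °C → rt
Reagents that add atoms: tert-butyldimethylsilyl chloride (TBSCl), C[Si](C)(Cl)C(C)(C)C; meta-chloroperoxybenzoic acid (mCPBA), OOC(=O)c1cccc(Cl)c1
Why: Kinetic α'-deprotonation and O-silylation give the cross-conjugated 2-silyloxydiene, whose Rubottom oxidation (peracid epoxidation of the enol ether, ring opening, 1,4-silyl shift) occurs anti to the neighbouring isopropenyl group and so places the C6 oxygen trans to the C1 substituent.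

**Step 2**
Reactants: 3 (5R,6R)-6-(tert-butyldimethylsilyloxy)carvone
Product: 4 allylic chloride [(5R,6R)-6-(tert-butyldimethylsilyloxy)-5-(3-chloroprop-1-en-2-yl)-2-methylcyclohex-2-en-1-one]
Conditions: Ca(OCl)2, CO2 (dry ice), CH2Cl2/H2O, 0 °C
Reagents that add atoms: calcium hypochlorite, [Ca+2].[O-]Cl.[O-]Cl
Why: Ene-type allylic chlorination by HOCl in which chlorine adds to the terminal CH2 of the electron-rich 1,1-disubstituted alkene and a methyl proton is lost, while the enone alkene is too electron-poor to react and no stereocentre is touched.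

**Step 3**
Reactants: 4 allylic chloride
Product: 5 enal [2-[(1R,6R)-6-(tert-butyldimethylsilyloxy)-4-methyl-5-oxocyclohex-3-en-1-yl]prop-2-enal]
Conditions: N-methylmorpholine N-oxide, NaI (cat.), MeCN, rt → 40 °C
Reagents that add atoms: N-methylmorpholine N-oxide (NMO), C[N+]1([O-])CCOCC1
Why: Kornblum-type (Ganem) N-oxide oxidation in which the N-oxide oxygen displaces the allylic chloride (SN2 and SN2' give the same product) and loss of N-methylmorpholine from the alkoxyammonium salt delivers the 2-substituted acrolein without touching the stereocentres.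

**Step 4**
Reactants: 5 enal; 6 allylmagnesium bromide
Product: 8 (S)-homoallylic alcohol [(5R,6R)-6-(tert-butyldimethylsilyloxy)-5-[(3S)-3-hydroxyhexa-1,5-dien-2-yl]-2-methylcyclohex-2-en-1-one], via (−)-B-allyldiisopinocampheylborane 7 (not isolated)
Conditions: (−)-Ipc2BOMe, CH2=CHCH2MgBr (0.95 equiv to boron), Et2O, 0 °C → rt; then 5, −78 °C; HOCH2CH2NH2 work-up
Reagents that add atoms: none
Why: Brown asymmetric allylboration in which the (+)-α-pinene-derived reagent delivers allyl through a chair six-membered transition state to the Si face of the aldehyde, setting C8 as S under reagent control, the aldehyde reacting far faster than the ring ketone; the amine work-up avoids alkaline peroxide, which would epoxidise the enone.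

**Step 5**
Reactants: 8 (S)-homoallylic alcohol; 9 2-methylbut-2-ene
Product: 10 prenyl alcohol [(5R,6R)-6-(tert-butyldimethylsilyloxy)-5-[(3S)-3-hydroxy-6-methylhepta-1,5-dien-2-yl]-2-methylcyclohex-2-en-1-one]
Conditions: second-generation Grubbs catalyst RuCl2(=CHPh)(H2IMes)(PCy3) (5 mol%), 2-methylbut-2-ene/CH2Cl2, 40 °C
Reagents that add atoms: none
Why: Olefin cross-metathesis in which only the monosubstituted vinyl group engages the catalyst (the 1,1-disubstituted and enone alkenes are inert) and excess 2-methylbut-2-ene caps it as the trisubstituted prenyl terminus with loss of propene, no stereocentre being involved.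

**Step 6**
Reactants: 10 prenyl alcohol; 11 angelic acid
Product: 13 C8 angelate enone [(3S)-2-[(1R,6R)-6-(tert-butyldimethylsilyloxy)-4-methyl-5-oxocyclohex-3-en-1-yl]-6-methylhepta-1,5-dien-3-yl (2Z)-2-methylbut-2-enoate], via mixed anhydride 12 (not isolated)
Conditions: 11, 2,4,6-Cl3C6H2COCl, Et3N, toluene, rt; then 10, toluene, 80 °C (no DMAP)
Reagents that add atoms: none
Why: Yamaguchi-type esterification through the trichlorobenzoyl mixed anhydride, which without a nucleophilic catalyst transfers the (Z)-2-methylbut-2-enoyl group without isomerisation to tiglate and with retention at C8.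

**Step 7**
Reactants: 13 C8 angelate enone
Product: 14 C5 β-alcohol [(3S)-2-[(1R,5R,6R)-6-(tert-butyldimethylsilyloxy)-5-hydroxy-4-methylcyclohex-3-en-1-yl]-6-methylhepta-1,5-dien-3-yl (2Z)-2-methylbut-2-enoate]
Conditions: NaBH4, CeCl3·7H2O, MeOH, −78 → −40 °C
Reagents that add atoms: none
Why: Luche 1,2-reduction in which axial hydride attack on the half-chair enone (C1 and C6 substituents both equatorial) gives the equatorial C5 alcohol, cis to the side chain and trans to the silyloxy group as in carvone to cis-carveol, while the conjugated ester is untouched.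

**Step 8**
Reactants: 14 C5 β-alcohol; 11 angelic acid
Product: 15 bis-angelate silyl ether [(1S,5R,6R)-6-(tert-butyldimethylsilyloxy)-2-methyl-5-[(3S)-6-methyl-3-{[(2Z)-2-methylbut-2-enoyl]oxy}hepta-1,5-dien-2-yl]cyclohex-2-en-1-yl (2Z)-2-methylbut-2-enoate]
Conditions: 11, PPh3, DIAD, toluene, 0 °C → rt
Reagents that add atoms: none
Why: Mitsunobu esterification in which angelate displaces the allylic oxyphosphonium by SN2 with inversion (the cis-carveol to trans-carveyl ester precedent), placing the C5 ester on the α face cis to the C6 silyloxy group under non-basic conditions that leave the Z esters intact.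

**Step 9**
Reactants: 15 bis-angelate silyl ether
Product: 16 triene hydroxy bis-angelate [(1S,5R,6R)-6-hydroxy-2-methyl-5-[(3S)-6-methyl-3-{[(2Z)-2-methylbut-2-enoyl]oxy}hepta-1,5-dien-2-yl]cyclohex-2-en-1-yl (2Z)-2-methylbut-2-enoate]
Conditions: HF·pyridine, pyridine, THF, 0 °C → rt
Reagents that add atoms: none
Why: Fluoride-mediated desilylation under buffered acidic conditions, which cleaves the secondary silyl ether without generating the alkoxide that would trigger 1,2-acyl migration from C5 to C6, no stereocentre being affected.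

**Step 10**
Reactants: 16 triene hydroxy bis-angelate
Product: 17 target diepoxide CNP0296086.5
Conditions: Shi ketone (1,2:4,5-di-O-isopropylidene-β-D-erythro-2,3-hexodiulo-2,6-pyranose, 3 equiv), Oxone (2KHSO5·KHSO4·K2SO4), NaHCO3, MeCN/aq. Na2EDTA, 0 °C, pH 7.5–8
Reagents that add atoms: potassium peroxymonosulfate (KHSO5 of Oxone), [K+].[O-]S(=O)(=O)OO
Why: Twofold Shi asymmetric epoxidation in one operation, in which the chiral dioxirane attacks only the two electron-rich trisubstituted alkenes (the 1,1-disubstituted alkene next to the C8 ester and the angelate alkenes are deactivated) through spiro transition states that make the CH–O carbon R at both C10 and C3, the ring face so chosen also being the one anti to the pseudoaxial C5 angelate (matched), so both oxiranes and three stereocentres are set together while the near-neutral pH suppresses acyl migration to the free C6 hydroxyl.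

**Compound list**
1 | (S)-(+)-carvone, (5S)-2-methyl-5-(prop-1-en-2-yl)cyclohex-2-en-1-one | C=C(C)[C@H]1CC=C(C)C(=O)C1 | starting material
2 | (5S)-3-(tert-butyldimethylsilyloxy)-2-methyl-5-(prop-1-en-2-yl)cyclohexa-1,3-diene (cross-conjugated silyl dienol ether of 1, not isolated) | C=C(C)[C@H]1CC=C(C)C(O[Si](C)(C)C(C)(C)C)=C1 | intermediate
3 | (5R,6R)-6-(tert-butyldimethylsilyloxy)-2-methyl-5-(prop-1-en-2-yl)cyclohex-2-en-1-one (silyloxy trans to isopropenyl) | C=C(C)[C@H]1CC=C(C)C(=O)[C@@H]1O[Si](C)(C)C(C)(C)C | intermediate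
4 | (5R,6R)-6-(tert-butyldimethylsilyloxy)-5-(3-chloroprop-1-en-2-yl)-2-methylcyclohex-2-en-1-one | C=C(CCl)[C@H]1CC=C(C)C(=O)[C@@H]1O[Si](C)(C)C(C)(C)C | intermediate
5 | 2-[(1R,6R)-6-(tert-butyldimethylsilyloxy)-4-methyl-5-oxocyclohex-3-en-1-yl]prop-2-enal | C=C(C=O)[C@H]1CC=C(C)C(=O)[C@@H]1O[Si](C)(C)C(C)(C)C | intermediate
6 | allylmagnesium bromide | C=CC[Mg]Br | starting material
7 | (−)-B-allyldiisopinocampheylborane (both isopinocampheyl groups from (+)-α-pinene, not isolated) | C=CCB([C@@H]1C[C@@H]2C[C@H]([C@H]1C)C2(C)C)[C@@H]1C[C@@H]2C[C@H]([C@H]1C)C2(C)C | intermediate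
8 | (5R,6R)-6-(tert-butyldimethylsilyloxy)-5-[(3S)-3-hydroxyhexa-1,5-dien-2-yl]-2-methylcyclohex-2-en-1-one | C=C([C@H](CC=C)O)[C@H]1CC=C(C)C(=O)[C@@H]1O[Si](C)(C)C(C)(C)C | intermediate
9 | 2-methylbut-2-ene | CC=C(C)C | starting material
10 | (5R,6R)-6-(tert-butyldimethylsilyloxy)-5-[(3S)-3-hydroxy-6-methylhepta-1,5-dien-2-yl]-2-methylcyclohex-2-en-1-one | C=C([C@H](CC=C(C)C)O)[C@H]1CC=C(C)C(=O)[C@@H]1O[Si](C)(C)C(C)(C)C | intermediate
11 | angelic acid, (2Z)-2-methylbut-2-enoic acid | C/C=C(/C)C(=O)O | starting material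
12 | (2Z)-2-methylbut-2-enoic 2,4,6-trichlorobenzoic anhydride (not isolated) | C/C=C(/C)C(=O)OC(=O)c1c(Cl)cc(Cl)cc1Cl | intermediate
13 | (3S)-2-[(1R,6R)-6-(tert-butyldimethylsilyloxy)-4-methyl-5-oxocyclohex-3-en-1-yl]-6-methylhepta-1,5-dien-3-yl (2Z)-2-methylbut-2-enoate | C=C([C@H](CC=C(C)C)OC(=O)/C(C)=C\C)[C@H]1CC=C(C)C(=O)[C@@H]1O[Si](C)(C)C(C)(C)C | intermediate
14 | (3S)-2-[(1R,5R,6R)-6-(tert-butyldimethylsilyloxy)-5-hydroxy-4-methylcyclohex-3-en-1-yl]-6-methylhepta-1,5-dien-3-yl (2Z)-2-methylbut-2-enoate (ring OH β, trans to the silyloxy group) | C=C([C@H](CC=C(C)C)OC(=O)/C(C)=C\C)[C@H]1CC=C(C)[C@@H](O)[C@@H]1O[Si](C)(C)C(C)(C)C | intermediate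
15 | (1S,5R,6R)-6-(tert-butyldimethylsilyloxy)-2-methyl-5-[(3S)-6-methyl-3-{[(2Z)-2-methylbut-2-enoyl]oxy}hepta-1,5-dien-2-yl]cyclohex-2-en-1-yl (2Z)-2-methylbut-2-enoate | C=C([C@H](CC=C(C)C)OC(=O)/C(C)=C\C)[C@H]1CC=C(C)[C@H](OC(=O)/C(C)=C\C)[C@@H]1O[Si](C)(C)C(C)(C)C | intermediate
16 | (1S,5R,6R)-6-hydroxy-2-methyl-5-[(3S)-6-methyl-3-{[(2Z)-2-methylbut-2-enoyl]oxy}hepta-1,5-dien-2-yl]cyclohex-2-en-1-yl (2Z)-2-methylbut-2-enoate | C=C([C@H](CC=C(C)C)OC(=O)/C(C)=C\C)[C@H]1CC=C(C)[C@H](OC(=O)/C(C)=C\C)[C@@H]1O | intermediate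
17 | (1R,2R,3R,4R,6R)-4-[(3S)-4-[(2R)-3,3-dimethyloxiran-2-yl]-3-{[(2Z)-2-methylbut-2-enoyl]oxy}but-1-en-2-yl]-3-hydroxy-1-methyl-7-oxabicyclo[4.1.0]heptan-2-yl (2Z)-2-methylbut-2-enoate (CNP0296086.5) | C=C([C@H](C[C@H]1OC1(C)C)OC(=O)/C(C)=C\C)[C@H]1C[C@H]2O[C@@]2(C)[C@H](OC(=O)/C(C)=C\C)[C@@H]1O | target

**Totals**
Total step count: 10. Longest linear sequence: 10 steps, from (S)-carvone 1.

**Three steps most likely to fail**

Step 10 (twofold epoxidation of 16). The risks are over-oxidation of the 1,1-disubstituted alkene, incomplete or wrong-face reaction at the ring alkene, and angelate migration to the free C6 hydroxyl. The fallback sets out from 15 and returns at 17, and separates the two oxidations while the C6 oxygen is still silylated. Compound 15 is epoxidised with the same D-fructose-derived ketone under the catalytic carbonate-buffered protocol (0.3 equiv ketone, Oxone, K2CO3, MeCN/dimethoxymethane/aqueous buffer pH 10.5, 0 °C) and stopped after the more reactive prenyl alkene has reacted, giving the side-chain (R)-monoepoxide F1. The ring alkene of F1 is then epoxidised under substrate control with mCPBA/NaHCO3 in CH2Cl2 at 0 °C, anti to the pseudoaxial C5 angelate, giving the diepoxide silyl ether F2. If the ring alkene already reacts in the first operation, F2 is obtained directly. Desilylation of F2 with Bu4NF buffered with AcOH in THF at 0 °C gives 17.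

Step 8 (Mitsunobu inversion at C5 with angelic acid). The risks are slow SN2 next to the silyloxy group, SN2' attack at C3 and elimination to the diene. The fallback sets out from 13 and returns at 15, and replaces inversion by a reagent-controlled reduction followed by a retentive acylation. Enone 13 is reduced with (S)-2-methyl-CBS-oxazaborolidine and catecholborane in toluene at −78 °C, which should deliver hydride to the β face when the alkenyl carbon acts as the large group; the enantiomeric catalyst is the check if that assignment is wrong. This gives the C5 α-alcohol F3, which is acylated with 11 through mixed anhydride 12 as in step 6 to give 15. The same acylation rescues the route if step 7 itself gives the α-alcohol.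

Step 3 (N-oxide oxidation of 4 to the 2-substituted acrolein 5). The risks are sluggish displacement of the chloride and loss of the sensitive enal. The fallback sets out from 4 and returns at 5, and introduces the oxygen by substitution and makes the aldehyde in a separate alcohol oxidation. Chloride 4 is treated with HCO2Na and catalytic Bu4NBr in DMF at 40 °C to give the allylic formate F4. Mild methanolysis (NaHCO3, MeOH, rt) gives the allylic alcohol F5. Oxidation with MnO2 in CH2Cl2 at rt gives 5, which is used at once in step 4.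

**Further compounds**
F1 | step 10 | side-chain (R)-monoepoxide of 15 (ring alkene intact, C6 TBS ether) | C=C([C@H](C[C@H]1OC1(C)C)OC(=O)/C(C)=C\C)[C@H]1CC=C(C)[C@H](OC(=O)/C(C)=C\C)[C@@H]1O[Si](C)(C)C(C)(C)C
F2 | step 10 | C6 tert-butyldimethylsilyl ether of 17 (both oxiranes in place) | C=C([C@H](C[C@H]1OC1(C)C)OC(=O)/C(C)=C\C)[C@H]1C[C@H]2O[C@@]2(C)[C@H](OC(=O)/C(C)=C\C)[C@@H]1O[Si](C)(C)C(C)(C)C
F3 | step 8 | C5 epimer of 14 (ring OH α, cis to the silyloxy group) | C=C([C@H](CC=C(C)C)OC(=O)/C(C)=C\C)[C@H]1CC=C(C)[C@H](O)[C@@H]1O[Si](C)(C)C(C)(C)C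
F4 | step 3 | allylic formate, 2-[(1R,6R)-6-(tert-butyldimethylsilyloxy)-4-methyl-5-oxocyclohex-3-en-1-yl]prop-2-en-1-yl formate | C=C(COC=O)[C@H]1CC=C(C)C(=O)[C@@H]1O[Si](C)(C)C(C)(C)C
F5 | step 3 | allylic alcohol, (5R,6R)-6-(tert-butyldimethylsilyloxy)-5-(3-hydroxyprop-1-en-2-yl)-2-methylcyclohex-2-en-1-one | C=C(CO)[C@H]1CC=C(C)C(=O)[C@@H]1O[Si](C)(C)C(C)(C)C
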